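A small charge comes first: 0.90 mM of impurity, far less than the 0.40 M of each substrate, yet it stands against a catalyst charge of only 2.00 mM.

| flask | left-handed substrate | right-handed substrate | coupling partner | free catalyst | impurity | remark | time |
|---|---|---|---|---|---|---|---|
| amber | 0.40 M | 0.40 M | 1 equiv | 0.5 mol% | 0.90 mM | the very flask that is asked about, followed so far |  |
| green | 0.40 M | 0.40 M | 0.67 equiv | 0.5 mol% | 0.90 mM | run made earlier |  |
| flask | 0.40 M | 0.40 M | 1.00 equiv | 0.5 mol% | 0.90 mM |  | 1.5 h |

| run | time / min | left-handed substrate / % | right-handed substrate / % |
|---|---|---|---|
| amber | 2.00 | 46 | 50 |
| amber | 5.00 | 42 | 52 |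
| amber | 12.0 | 38 | 50 |
| amber | 25.0 | 29 | 48 |
| green | 3.00 | 49 | 50 |
| green | 6.00 | 42 | 49 |
| green | 15.0 | 36 | 50 |
| green | 40.0 | 31 | 51 |

(scatter of a reading: 1.5 percentage points)

- part of the left-handed substrate and right-handed substrate charged together that has reacted at 1.5 h
- excess of left-handed product over right-handed product in the product at 1.5 h
- excess of right-handed substrate over left-handed substrate among what is left of the two at 1.5 h

- free catalyst is single-handed; left-handed substrate and right-handed substrate are mirror images of each other, charged as a racemate, each of them at the stated concentration
- an excess is the difference of the two amounts in percent of their sum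
- an excess is below zero if the other one leads

Suppose each impurity takes one free catalyst for good. Then we should carry the poison ratio, impurity charged over catalyst charged, which in amber is 0.450. Counted this way, the rate should fall within the first minutes to 55.0% of its opening value and then go on, not stop.

The amber readings give a second way, from the clock instead of the charges. Left-handed substrate and coupling partner are charged equally, and right-handed substrate stays flat within scatter. So if the rate goes with the product of the two, the inverse of [left-handed substrate], taken as a fraction of the two substrates charged together, climbs in a straight line. Its slope up to 2.00 min is 0.0870 min⁻¹, and from 5.00 min to 25.0 min it is 0.0534 min⁻¹. The ratio of late to early is 0.614. That is a loose reading, since the early slope rests on a drop of 4 percentage points read to 1.5 points, but it agrees with the count within that scatter, and the two come from different things.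

We therefore trust the late slope to last. Carried from 25.0 min to 1.5 h, it leaves 14.5% of left-handed substrate in amber. Beside the last amber reading of 48% of right-handed substrate, held flat, that gives our own excess of right-handed substrate over left-handed substrate of 53.6%. The right-handed readings, good to 1.5 points, are too flat to give us a figure for the excess in the product.

The forecast, which said the fast start “may reflect the impurity slowly poisoning some catalyst”, stood at 39% reacted, 89% excess in the product and 57% in the substrate.

The flask gives 40.8% reacted, 80.7% in the product and 55.6% in the substrate, with 3.94% of right-handed product beside 36.8% of left-handed product, by these steps: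

    free catalyst + left-handed substrate ⇌ catalyst intermediate A (K = 2.71 M⁻¹, k = 39.6 M⁻¹ s⁻¹)
    free catalyst + right-handed substrate ⇌ catalyst intermediate B (K = 0.857 M⁻¹, k = 20.7 M⁻¹ s⁻¹)
    coupling partner + catalyst intermediate A → free catalyst + left-handed product (k = 1.18 M⁻¹ s⁻¹)
    coupling partner + catalyst intermediate B → free catalyst + right-handed product (k = 0.226 M⁻¹ s⁻¹)
    2 free catalyst ⇌ resting dimer (K = 510 M⁻¹, k = 18.6 M⁻¹ s⁻¹)
    free catalyst + impurity → spent catalyst (k = 42.6 M⁻¹ s⁻¹)

In this flask spent catalyst stands at 45.0% by 0.150 h and at 45.0% by 1.50 h, with impurity at 0%, which is the poison ratio of 0.450 read as a share; left-handed substrate ends at 13.1% beside our 14.5%. The neighbour charged with 0.12 mol% of free catalyst has a poison ratio of 1.88, above unity, so the count leaves 46.8% of its impurity over. That neighbour shows 46.7% of impurity, 100% spent catalyst and 1.15% reacted.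

(The data were generated by integration on assumed constants; scatter was added.)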